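The dioxolane (ring atoms O1, O2, C3, C4, C5; chain C6–C15 on C5) is disconnected at C5–O1 and C3–O2. Without the acetic acid arm, C3, C4 and C5 map onto the carbonyl, α- and β-carbons of an (E)-methyl enone with a fully substituted β-carbon, and O2–O1 is one molecule of H2O2. One amine-catalysed conjugate hydroperoxidation with spontaneous peroxyhemiketal closure should thus create both C–O bonds, the peroxide ring and the quaternary stereocentre C5. The precursor is an acyclic trienone that already holds C7 from (R)-citronellal and the complete phenyl-capped diene chain. The C3 arm follows by ketene acetal addition to the derived peroxycarbenium ion.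

Key step: step 9

Remark (numbering): O1 is bonded to C5 and O2 to C3; C6 is the CH2 on C5, C7 the methyl-bearing stereocentre, C10=C11 and C14=C15 the chain alkenes, C15 carries the phenyl group.

Assumption: the facial sense of a cinchona primary amine on a β,β-dialkyl enone is extrapolated from β-monosubstituted enones. The quinine-derived amine is written in step 9; its quinidine-derived pseudoenantiomer takes its place, with nothing else changed, if a pilot run shows the (5S) series.

Remark (handling): concentrated H2O2 and all peroxidic compounds are to be handled on small scale, cold, and free of transition-metal traces.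

**Step 1**
Reactants: 1 (E)-5-phenylpent-4-enoic acid
Product: 2 (E)-5-phenylpent-4-en-1-ol
Conditions: LiAlH4, THF, 0 °C → rt; H2O quench
Reagents that add atoms: none
Why: Hydride reduction of the carboxylic acid should stop cleanly at the primary alcohol, since the isolated styrene double bond is neither conjugated to the carbonyl group nor within reach of alkoxide-directed hydroalumination.

**Step 2**
Reactants: 2 (E)-5-phenylpent-4-en-1-ol
Product: 3 1-phenyl-5-{[(4E)-5-phenylpent-4-en-1-yl]sulfanyl}-1H-tetrazole
Conditions: 1-phenyl-1H-tetrazole-5-thiol, PPh3, DIAD, THF, 0 °C → rt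
Reagents that add atoms: 1-phenyl-1H-tetrazole-5-thiol, Sc1nnnn1-c1ccccc1
Why: In this Mitsunobu thioetherification the acidic tetrazolethiol should displace the activated primary alcohol by SN2 without touching the alkene.

**Step 3**
Reactants: 3 1-phenyl-5-{[(4E)-5-phenylpent-4-en-1-yl]sulfanyl}-1H-tetrazole
Product: 5 1-phenyl-5-{[(4E)-5-phenylpent-4-en-1-yl]sulfonyl}-1H-tetrazole
Conditions: 30% aq. H2O2 (excess), (NH4)6Mo7O24·4H2O (10 mol%), EtOH, 0 °C → rt
Reagents that add atoms: hydrogen peroxide (compound 4), OO
Why: Molybdate-catalysed oxidation should take the sulfide through the sulfoxide to the sulfone, because the peroxomolybdate oxidises sulfur far faster than it epoxidises a conjugated 1,2-disubstituted alkene.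

**Step 4**
Reactants: 6 (R)-citronellal, (3R)-3,7-dimethyloct-6-enal
Product: 7 (4R)-4,8-dimethylnon-7-en-1-yne
Conditions: dimethyl (1-diazo-2-oxopropyl)phosphonate, K2CO3, MeOH, 0 °C → rt
Reagents that add atoms: dimethyl (1-diazo-2-oxopropyl)phosphonate, CC(=O)C(=[N+]=[N-])P(=O)(OC)OC
Why: Ohira–Bestmann homologation converts the aldehyde into the terminal alkyne under mild carbonate conditions, and the stereocentre, which lies β to the carbonyl and cannot be enolised, should stay (R).

**Step 5**
Reactants: 7 (4R)-4,8-dimethylnon-7-en-1-yne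
Product: 8 (4R)-4-methylhept-6-ynal
Conditions: O3 (metered to first excess), CH2Cl2–MeOH (4:1), NaHCO3, −78 °C; then Me2S, −78 °C → rt
Reagents that add atoms: ozone, [O-][O+]=O
Why: Ozonolysis with reductive work-up should cleave only the electron-rich trisubstituted alkene, which reacts with ozone far faster than a terminal alkyne, and it leaves the stereocentre untouched.

**Step 6**
Reactants: 5 1-phenyl-5-{[(4E)-5-phenylpent-4-en-1-yl]sulfonyl}-1H-tetrazole; 8 (4R)-4-methylhept-6-ynal
Product: 9 [(1E,5E,9R)-9-methyldodeca-1,5-dien-11-yn-1-yl]benzene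
Conditions: 5, KN(SiMe3)2, DME, −60 °C; then 8, −60 °C → rt
Reagents that add atoms: none
Why: In this Julia–Kocienski olefination the pre-formed potassium sulfonyl carbanion adds to the unbranched aldehyde faster than it could deprotonate the alkyne, Smiles rearrangement and loss of SO2 and the tetrazolone follow, and the potassium/DME combination should favour the (E)-alkene at C10=C11 (a minor Z isomer, if formed, being removable on AgNO3-impregnated silica).

**Step 7**
Reactants: 9 [(1E,5E,9R)-9-methyldodeca-1,5-dien-11-yn-1-yl]benzene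
Product: 11 (3E,6R,9E,13E)-4,6-dimethyl-14-phenyltetradeca-3,9,13-trien-2-ol (both C2 epimers), via alkenylalane 10 (not isolated)
Conditions: Cp2ZrCl2 (25 mol%), AlMe3 (2.5 equiv), CH2Cl2, 0 °C → rt; volatiles removed in vacuo; CH2Cl2, MeCHO (5 equiv), −78 → 0 °C; aq. KNaC4H4O6
Reagents that add atoms: trimethylaluminium, C[Al](C)C; acetaldehyde, CC=O
Why: Zirconium-catalysed methylalumination of the terminal alkyne (Negishi carboalumination) adds CH3 and aluminium syn with the methyl on the internal carbon, and the alkenyl–aluminium bond then adds to acetaldehyde with retention, so the trisubstituted alkene should be (E); the internal alkenes do not carbometalate, and the uncontrolled carbinol centre is removed in step 8.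

**Step 8**
Reactants: 11 (3E,6R,9E,13E)-4,6-dimethyl-14-phenyltetradeca-3,9,13-trien-2-ol
Product: 12 (3E,6R,9E,13E)-4,6-dimethyl-14-phenyltetradeca-3,9,13-trien-2-one
Conditions: activated MnO2 (excess), CH2Cl2, rt
Reagents that add atoms: none
Why: MnO2 oxidises allylic alcohols selectively under neutral heterogeneous conditions, so both carbinol epimers should converge on the (E)-enone without E/Z isomerisation or double-bond migration.

**Step 9**
Reactants: 12 (3E,6R,9E,13E)-4,6-dimethyl-14-phenyltetradeca-3,9,13-trien-2-one; 4 hydrogen peroxide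
Product: 14 (5R)-3,5-dimethyl-5-[(2R,5E,9E)-2-methyl-10-phenyldeca-5,9-dien-1-yl]-1,2-dioxolan-3-ol (both C3 epimers), via β-hydroperoxy ketone 13 (not isolated)
Conditions: 9-amino-9-deoxy-epi-quinine·Cl3CCO2H (20 mol%), 50% aq. H2O2 (5 equiv), 1,4-dioxane, 25–30 °C
Reagents that add atoms: none
Why: Proposed new method: the primary amine condenses with the sterically open methyl ketone of 12 to give a catalyst-bound iminium ion, H2O2 held through hydrogen bonds by the protonated quinuclidine attacks the β-carbon to make the C5–O1 bond, and hydrolysis of the peroxy-enamine sets free β-hydroperoxy ketone 13 and the amine. The closest known reaction type is the hydroperoxidation of β-monosubstituted acyclic enones with aqueous H2O2 under cinchona primary amine salt catalysis, which ends in 3-hydroxy-1,2-dioxolanes, while the epoxidation of β-substituted cyclic enones with the same catalysts shows that a fully substituted β-carbon can take up H2O2 in the iminium manifold; new here are the acyclic β,β-dialkyl enone and the tetrasubstituted peroxide carbon. The ring is closed by 5-exo-trig addition of the terminal hydroperoxide oxygen O2 to the ketone carbon C3, and because the cyclic peroxyhemiketal is the favoured tautomer, 13 is withdrawn from the retro-addition equilibrium as 14. C5 is set as (R) by the catalyst, which exposes one face of the (E)-iminium ion and should override the weak 1,3-bias of the C7 methyl group, whereas C3 arises as a mixture that is levelled in step 11. The step needs conjugate instead of carbonyl attack, an enone that keeps its E geometry, and no reaction at the other alkenes: the nucleophilic oxidant leaves the unactivated C10=C11 and styrene double bonds alone, the geometry comes pure from the syn-carbometalation, and a large excess of H2O2 at moderate temperature is chosen so that peroxide addition and hydrolysis outrun E/Z scrambling through the dienamine and collapse of the peroxy-enamine to the epoxy ketone.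

**Step 10**
Reactants: 14 (5R)-3,5-dimethyl-5-[(2R,5E,9E)-2-methyl-10-phenyldeca-5,9-dien-1-yl]-1,2-dioxolan-3-ol
Product: 15 (5R)-3-methoxy-3,5-dimethyl-5-[(2R,5E,9E)-2-methyl-10-phenyldeca-5,9-dien-1-yl]-1,2-dioxolane (both C3 epimers)
Conditions: MeOH, TsOH·H2O (5 mol%), 3 Å sieves, 0 °C → rt; NaHCO3 quench
Reagents that add atoms: methanol, CO
Why: Acid-catalysed exchange of the peroxyhemiketal hydroxyl for methoxyl (the peroxide counterpart of turning a lactol into its methyl acetal) should run through the oxygen-stabilised peroxycarbenium ion at C3, and both C3 epimers are acceptable because this centre is ionised again in step 11 while C5 and C7 take no part.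

**Step 11**
Reactants: 15 (5R)-3-methoxy-3,5-dimethyl-5-[(2R,5E,9E)-2-methyl-10-phenyldeca-5,9-dien-1-yl]-1,2-dioxolane
Product: 16 methyl 2-[(3S,5R)-3,5-dimethyl-5-[(2R,5E,9E)-2-methyl-10-phenyldeca-5,9-dien-1-yl]-1,2-dioxolan-3-yl]acetate
Conditions: tert-butyl[(1-methoxyethenyl)oxy]dimethylsilane (3 equiv), TiCl4 (1.1 equiv), CH2Cl2, −78 °C; H2O quench
Reagents that add atoms: tert-butyl[(1-methoxyethenyl)oxy]dimethylsilane, C=C(OC)O[Si](C)(C)C(C)(C)C
Why: TiCl4 ionises the ketal to the cyclic peroxycarbenium ion, which the silyl ketene acetal captures in a Mukaiyama-type addition known for 3-alkoxy-1,2-dioxolanes; attack on the face of C3 anti to the bulkier branched alkyl group on C5 (syn to the C5 methyl) should set C3 as (S), the minor C3 epimer being removed by chromatography.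

**Step 12**
Reactants: 16 methyl 2-[(3S,5R)-3,5-dimethyl-5-[(2R,5E,9E)-2-methyl-10-phenyldeca-5,9-dien-1-yl]-1,2-dioxolan-3-yl]acetate
Product: 17 2-[(3S,5R)-3,5-dimethyl-5-[(2R,5E,9E)-2-methyl-10-phenyldeca-5,9-dien-1-yl]-1,2-dioxolan-3-yl]acetic acid
Conditions: LiOH, THF–H2O, 0 °C → rt; then aq. HCl to pH 3
Reagents that add atoms: lithium hydroxide, [Li+].[OH-]
Why: Saponification should be safe because both peroxide-bearing carbons are fully substituted (no α-hydrogen for Kornblum–DeLaMare fragmentation) and hydroxide attacks the ester carbonyl much faster than it enolises the ester, so no stereocentre is touched.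

**Compound list**

1 | (E)-5-phenylpent-4-enoic acid | OC(=O)CC/C=C/c1ccccc1 | starting material
2 | (E)-5-phenylpent-4-en-1-ol | OCCC/C=C/c1ccccc1 | intermediate
3 | 1-phenyl-5-{[(4E)-5-phenylpent-4-en-1-yl]sulfanyl}-1H-tetrazole | S(CCC/C=C/c1ccccc1)c1nnnn1-c1ccccc1 | intermediate
4 | hydrogen peroxide | OO | starting material
5 | 1-phenyl-5-{[(4E)-5-phenylpent-4-en-1-yl]sulfonyl}-1H-tetrazole | O=S(=O)(CCC/C=C/c1ccccc1)c1nnnn1-c1ccccc1 | intermediate
6 | (R)-citronellal, (3R)-3,7-dimethyloct-6-enal | C[C@H](CCC=C(C)C)CC=O | starting material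
7 | (4R)-4,8-dimethylnon-7-en-1-yne | C#CC[C@H](C)CCC=C(C)C | intermediate
8 | (4R)-4-methylhept-6-ynal | C#CC[C@H](C)CCC=O | intermediate
9 | [(1E,5E,9R)-9-methyldodeca-1,5-dien-11-yn-1-yl]benzene | C#CC[C@H](C)CC/C=C/CC/C=C/c1ccccc1 | intermediate
10 | dimethyl[(1E,4R,7E,11E)-2,4-dimethyl-12-phenyldodeca-1,7,11-trien-1-yl]alumane (alkenylalane, not isolated) | C[Al](C)/C=C(\C)C[C@H](C)CC/C=C/CC/C=C/c1ccccc1 | intermediate
11 | (3E,6R,9E,13E)-4,6-dimethyl-14-phenyltetradeca-3,9,13-trien-2-ol (both C2 epimers) | CC(O)/C=C(\C)C[C@H](C)CC/C=C/CC/C=C/c1ccccc1 | intermediate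
12 | (3E,6R,9E,13E)-4,6-dimethyl-14-phenyltetradeca-3,9,13-trien-2-one | CC(=O)/C=C(\C)C[C@H](C)CC/C=C/CC/C=C/c1ccccc1 | intermediate
13 | (4R,6R,9E,13E)-4-hydroperoxy-4,6-dimethyl-14-phenyltetradeca-9,13-dien-2-one (β-hydroperoxy ketone, not isolated) | CC(=O)C[C@](C)(OO)C[C@H](C)CC/C=C/CC/C=C/c1ccccc1 | intermediate
14 | (5R)-3,5-dimethyl-5-[(2R,5E,9E)-2-methyl-10-phenyldeca-5,9-dien-1-yl]-1,2-dioxolan-3-ol (both C3 epimers) | C[C@H](CC/C=C/CC/C=C/c1ccccc1)C[C@]1(C)CC(C)(O)OO1 | intermediate
15 | (5R)-3-methoxy-3,5-dimethyl-5-[(2R,5E,9E)-2-methyl-10-phenyldeca-5,9-dien-1-yl]-1,2-dioxolane (both C3 epimers) | C[C@H](CC/C=C/CC/C=C/c1ccccc1)C[C@]1(C)CC(C)(OC)OO1 | intermediate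
16 | methyl 2-[(3S,5R)-3,5-dimethyl-5-[(2R,5E,9E)-2-methyl-10-phenyldeca-5,9-dien-1-yl]-1,2-dioxolan-3-yl]acetate | C[C@H](CC/C=C/CC/C=C/c1ccccc1)C[C@]1(C)C[C@@](C)(CC(=O)OC)OO1 | intermediate
17 | 2-[(3S,5R)-3,5-dimethyl-5-[(2R,5E,9E)-2-methyl-10-phenyldeca-5,9-dien-1-yl]-1,2-dioxolan-3-yl]acetic acid | C[C@H](CC/C=C/CC/C=C/c1ccccc1)C[C@]1(C)C[C@@](C)(CC(=O)O)OO1 | target

Total step count: 12
Longest linear sequence: 10 steps (steps 1–3 and 6–12, from compound 1)

**Steps most likely to fail**

Step 9 (bears the label). The iminium ion of a β,β-dialkyl enone may form and turn over slowly, the E geometry may erode through the dienamine, H2O2 may reach both faces of C5, or the peroxy-enamine may collapse to the epoxy ketone. The fallback uses known chemistry, gives up catalyst control and uses the fixed C7 centre as a resolving handle. It sets out from 12: the long-known uncatalysed addition of concentrated aqueous H2O2 to β,β-dialkyl methyl enones (the reaction type that converts mesityl oxide into 3,5,5-trimethyl-1,2-dioxolan-3-ol; excess 50% H2O2, dioxane, rt, no amine) should give 14 together with its C5 epimer, (5S)-3,5-dimethyl-5-[(2R,5E,9E)-2-methyl-10-phenyldeca-5,9-dien-1-yl]-1,2-dioxolan-3-ol F1. The mixture is carried through steps 10 and 11, in which F1 becomes (5S)-3-methoxy-3,5-dimethyl-5-[(2R,5E,9E)-2-methyl-10-phenyldeca-5,9-dien-1-yl]-1,2-dioxolane F2 and then methyl 2-[(3R,5S)-3,5-dimethyl-5-[(2R,5E,9E)-2-methyl-10-phenyldeca-5,9-dien-1-yl]-1,2-dioxolan-3-yl]acetate F3. The diastereomers 16 and F3 are separated by preparative HPLC, and the route is rejoined at 16.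

Step 11. Stoichiometric TiCl4 may break the O–O bond heterolytically or start cationic reactions at the styrene before the ketene acetal reaches the peroxycarbenium ion, and the later hydroxide step is a second exposure of the β-peroxy ester. In the fallback the two-carbon arm enters at the aldehyde oxidation level and is oxidised afterwards, so that neither a stoichiometric metal halide nor a basic hydrolysis is needed. This fallback does not improve the facial selectivity at C3; any C3 epimer would still have to be separated, at the aldehyde or acid stage. It sets out from 15: trimethyl(vinyloxy)silane under catalytic Me3SiOTf (CH2Cl2, −78 °C) should give 2-[(3S,5R)-3,5-dimethyl-5-[(2R,5E,9E)-2-methyl-10-phenyldeca-5,9-dien-1-yl]-1,2-dioxolan-3-yl]acetaldehyde F4. Pinnick oxidation (NaClO2, NaH2PO4, 2-methylbut-2-ene, t-BuOH–H2O) then converts F4 directly into 17, where the route is rejoined, bypassing 16 and step 12.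

Step 7. Transfer of the alkenyl group from aluminium to the enolisable, volatile acetaldehyde may be slow, so that methyl transfer from residual AlMe3 and self-condensation of the aldehyde take over. The fallback separates carbometalation from carbonyl addition. It sets out from 9: the alkenylalane 10 is quenched with I2 (THF, −30 °C) to give the isolable [(1E,5E,9R,11E)-12-iodo-9,11-dimethyldodeca-1,5,11-trien-1-yl]benzene F5. A Nozaki–Hiyama–Kishi reaction (CrCl2, catalytic NiCl2, DMSO, MeCHO, rt) should then couple F5 with acetaldehyde with retention of the alkene geometry, returning to the route at 11.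

**Further compounds**

F1 | step 9 | (5S)-3,5-dimethyl-5-[(2R,5E,9E)-2-methyl-10-phenyldeca-5,9-dien-1-yl]-1,2-dioxolan-3-ol (both C3 epimers) | C[C@H](CC/C=C/CC/C=C/c1ccccc1)C[C@@]1(C)CC(C)(O)OO1
F2 | step 9 | (5S)-3-methoxy-3,5-dimethyl-5-[(2R,5E,9E)-2-methyl-10-phenyldeca-5,9-dien-1-yl]-1,2-dioxolane (both C3 epimers) | C[C@H](CC/C=C/CC/C=C/c1ccccc1)C[C@@]1(C)CC(C)(OC)OO1
F3 | step 9 | methyl 2-[(3R,5S)-3,5-dimethyl-5-[(2R,5E,9E)-2-methyl-10-phenyldeca-5,9-dien-1-yl]-1,2-dioxolan-3-yl]acetate | C[C@H](CC/C=C/CC/C=C/c1ccccc1)C[C@@]1(C)C[C@](C)(CC(=O)OC)OO1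
F4 | step 11 | 2-[(3S,5R)-3,5-dimethyl-5-[(2R,5E,9E)-2-methyl-10-phenyldeca-5,9-dien-1-yl]-1,2-dioxolan-3-yl]acetaldehyde | C[C@H](CC/C=C/CC/C=C/c1ccccc1)C[C@]1(C)C[C@@](C)(CC=O)OO1
F5 | step 7 | [(1E,5E,9R,11E)-12-iodo-9,11-dimethyldodeca-1,5,11-trien-1-yl]benzene | I/C=C(\C)C[C@H](C)CC/C=C/CC/C=C/c1ccccc1
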